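**Assumption:** the SMILES is taken literally. It gives (1R,5S,6S,9S,10R) in drimane numbering: 1β‑OAc, 5α‑H, 6α‑OAc (cis to the 9α‑OH, trans to the C10 methyl), 9α‑OH, 10β‑CH3.

**Numbering used in names:** drimane numbering (ring A = C1–C5, C10; ring B = C5–C10; C11 on C9, C12 on C8; β = face of the C10 methyl).

## Retrosynthetic overview

1. The C12 aldehyde is unmasked last from a diethyl acetal; the 6‑OAc comes from acylation of the 6α‑OH (the C1 acetate is carried from the diene stage).
2. The cis 6α,9α‑dioxygenation and the Δ7 alkene come from α‑face singlet‑oxygen [4+2] addition to a ring‑B 6,8‑diene, then O–O reduction.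
3. The 6,8‑dienal comes from base isomerisation of a 5,8‑diene Diels–Alder adduct, which sets the 5α‑H.
4. Ring B is formed by an intermolecular Diels–Alder reaction of (R)‑2,4,4‑trimethyl‑3‑vinylcyclohex‑2‑enyl acetate with 4,4‑diethoxybut‑2‑ynal, anti to the OAc, which sets C10.
5. Ring A is bought as a cyclohexanedione and elaborated by C‑methylation, Stork–Danheiser vinylation and CBS reduction, which sets C1, the only reagent‑controlled stereocentre.

## Route

**Step 1**
Reactants: 1, 4,4‑dimethylcyclohexane‑1,3‑dione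
Product: 2, 2,4,4‑trimethylcyclohexane‑1,3‑dione
Conditions: MeI, aq. NaOH, dioxane–H2O, 70 °C
Reagents that add atoms: iodomethane, CI
Why: C‑alkylation of the 1,3‑diketone enolate at the only carbon flanked by both carbonyls; no stereocentre is carried forward.

**Step 2**
Reactants: 2
Product: 3, 3‑isobutoxy‑2,6,6‑trimethylcyclohex‑2‑en‑1‑one
Conditions: i‑BuOH, p‑TsOH (cat.), toluene, reflux, Dean–Stark
Reagents that add atoms: isobutanol, CC(C)CO
Why: acid‑catalysed vinylogous ester formation occurs at the less hindered carbonyl, leaving the ketone next to the CMe2 carbon free.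

**Step 3**
Reactants: 3
Product: 4, 2,4,4‑trimethyl‑3‑vinylcyclohex‑2‑en‑1‑one
Conditions: CH2=CHMgBr, CeCl3, THF, −78 → 0 °C; then 1 M HCl, rt
Reagents that add atoms: vinylmagnesium bromide, C=C[Mg]Br; water, O
Why: Stork–Danheiser sequence; 1,2‑addition to the vinylogous ester carbonyl, then acidic hydrolysis and dehydration transposes the enone and places the vinyl group next to CMe2.

**Step 4**
Reactants: 4
Product: 5, (R)‑2,4,4‑trimethyl‑3‑vinylcyclohex‑2‑en‑1‑ol
Conditions: (S)‑Me‑CBS (20 mol %), catecholborane, toluene, −78 °C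
Reagents that add atoms: none
Why: Corey–Bakshi–Shibata 1,2‑reduction; the α‑methyl alkenyl arm acts as the large group and CH2 as the small group, so the (S)‑catalyst gives the (R)‑carbinol (future C1). Catecholborane at −78 °C avoids hydroboration of the diene.

**Step 5**
Reactants: 5
Product: 6, (R)‑2,4,4‑trimethyl‑3‑vinylcyclohex‑2‑en‑1‑yl acetate
Conditions: Ac2O, Et3N, DMAP (cat.), CH2Cl2, 0 °C
Reagents that add atoms: acetic anhydride, CC(=O)OC(C)=O
Why: DMAP‑catalysed acylation with retention; this installs the final C1 acetate early, which no later step cleaves because the route contains no hydride or strong‑base step.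

**Step 6**
Reactants: 7, 3,3‑diethoxyprop‑1‑yne
Product: 8, 4,4‑diethoxybut‑2‑ynal
Conditions: n‑BuLi, THF, −78 °C; DMF; inverse quench into cold aq. KH2PO4
Reagents that add atoms: N,N‑dimethylformamide, CN(C)C=O
Why: formylation of the lithium acetylide (Bouveault‑type) gives the mono‑acetal of acetylenedicarbaldehyde, a dienophile carrying both C11 and C12 at the aldehyde oxidation level.

**Step 7**
Reactants: 6 and 8
Product: 9, (1R,10S)‑1β‑acetoxy‑12,12‑diethoxydrima‑5,8‑dien‑11‑al (ring B is a 1,4‑cyclohexadiene; CHO on C9, CH(OEt)2 on C8; C10‑CH3 cis to 1‑OAc)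
Conditions: 8 (2 equiv), BHT (cat.), toluene (concentrated), 90 °C, sealed tube
Reagents that add atoms: none
Why: Diels–Alder reaction that forms ring B. The acetal‑bearing alkyne carbon bonds to the unhindered vinyl terminus and the formyl‑bearing carbon to the ring carbon ("ortho" orientation). The dienophile adds anti to the pseudoaxial allylic OAc, so the new C10 methyl ends up cis to the OAc.

**Step 8**
Reactants: 9
Product: 10, (1R,5S,10S)‑1β‑acetoxy‑12,12‑diethoxydrima‑6,8‑dien‑11‑al (trans ring fusion, 5α‑H)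
Conditions: DBU (1 equiv), toluene, rt → 50 °C
Reagents that add atoms: none
Why: vinylogous enolisation at the doubly allylic C7 and reprotonation at C5 give the fully conjugated dienal under thermodynamic control; protonation opposite the C10 methyl gives the trans‑fused 5α‑H.

**Step 9**
Reactants: 10
Product: 11, (1R,5S,6S,9S,10R)‑1β‑acetoxy‑12,12‑diethoxy‑6α,9α‑dihydroxydrim‑7‑en‑11‑al
Conditions: O2, TPP (cat.), visible light, CH2Cl2, −20 °C; then thiourea, MeOH, rt
Reagents that add atoms: dioxygen, O=O
Why: singlet‑oxygen [4+2] addition to the ring‑B cisoid diene from the α face (opposite the C10 and C4β methyls) gives the 6α,9α‑endoperoxide; thiourea reduction of the O–O bond gives the cis 6α,9α‑diol and the Δ7 alkene, with the C9 formyl left β.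

**Step 10**
Reactants: 11
Product: 12, (1R,5S,6S,9S,10R)‑1β,6α‑diacetoxy‑12,12‑diethoxy‑9α‑hydroxydrim‑7‑en‑11‑al
Conditions: Ac2O, pyridine, DMAP (cat.), CH2Cl2, 0 °C → rt
Reagents that add atoms: acetic anhydride, CC(=O)OC(C)=O
Why: DMAP‑catalysed acylation of the only secondary alcohol; the tertiary 9‑OH next to the formyl group is not acylated.

**Step 11**
Reactants: 12
Product: 13, (1R,5S,6S,9S,10R)‑1β,6α‑diacetoxy‑9α‑hydroxydrim‑7‑ene‑11,12‑dial
Conditions: PPTS, acetone–H2O (10:1), 40 °C
Reagents that add atoms: water, O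
Why: mild acetal hydrolysis through a conjugated oxocarbenium ion releases the C12 enal; the acetates and the tertiary alcohol survive and no stereocentre is touched.

## Compound list

1 | 4,4‑dimethylcyclohexane‑1,3‑dione | CC1(C)CCC(=O)CC1=O | starting material
2 | 2,4,4‑trimethylcyclohexane‑1,3‑dione | CC1C(=O)CCC(C)(C)C1=O | intermediate
3 | 3‑isobutoxy‑2,6,6‑trimethylcyclohex‑2‑en‑1‑one | CC1=C(OCC(C)C)CCC(C)(C)C1=O | intermediate
4 | 2,4,4‑trimethyl‑3‑vinylcyclohex‑2‑en‑1‑one | CC1=C(C=C)C(C)(C)CCC1=O | intermediate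
5 | (R)‑2,4,4‑trimethyl‑3‑vinylcyclohex‑2‑en‑1‑ol | CC1=C(C=C)C(C)(C)CC[C@H]1O | intermediate
6 | (R)‑2,4,4‑trimethyl‑3‑vinylcyclohex‑2‑en‑1‑yl acetate | CC1=C(C=C)C(C)(C)CC[C@H]1OC(C)=O | intermediate
7 | 3,3‑diethoxyprop‑1‑yne | C#CC(OCC)OCC | starting material
8 | 4,4‑diethoxybut‑2‑ynal | O=CC#CC(OCC)OCC | intermediate
9 | (1R,10S)‑1β‑acetoxy‑12,12‑diethoxydrima‑5,8‑dien‑11‑al | C1C(C(OCC)OCC)=C(C=O)[C@@]2(C)[C@H](OC(C)=O)CCC(C)(C)C2=C1 | intermediate
10 | (1R,5S,10S)‑1β‑acetoxy‑12,12‑diethoxydrima‑6,8‑dien‑11‑al | C1=CC(C(OCC)OCC)=C(C=O)[C@@]2(C)[C@H](OC(C)=O)CCC(C)(C)[C@H]12 | intermediate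
11 | (1R,5S,6S,9S,10R)‑1β‑acetoxy‑12,12‑diethoxy‑6α,9α‑dihydroxydrim‑7‑en‑11‑al | O[C@H]1C=C(C(OCC)OCC)[C@](O)(C=O)[C@@]2(C)[C@H](OC(C)=O)CCC(C)(C)[C@H]12 | intermediate
12 | (1R,5S,6S,9S,10R)‑1β,6α‑diacetoxy‑12,12‑diethoxy‑9α‑hydroxydrim‑7‑en‑11‑al | CC(=O)O[C@H]1C=C(C(OCC)OCC)[C@](O)(C=O)[C@@]2(C)[C@H](OC(C)=O)CCC(C)(C)[C@H]12 | intermediate
13 | (1R,5S,6S,9S,10R)‑1β,6α‑diacetoxy‑9α‑hydroxydrim‑7‑ene‑11,12‑dial | CC(=O)O[C@H]1C=C(C=O)[C@](O)(C=O)[C@@]2(C)[C@H](OC(C)=O)CCC(C)(C)[C@H]12 | target

## Step count and risks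

Total steps: 11. Longest linear sequence: 10 (steps 1–5 and 7–11; step 6 is a one‑step side branch).

Steps most likely to fail:

1. **Step 7 (Diels–Alder).** The diene is hindered, the ynal is heat‑sensitive, and the facial selectivity with OAc may be modest. Fallback: use dimethyl acetylenedicarboxylate on the TBS ether of 5 (symmetrical, robust, bulkier directing group). Then isomerise with DBU, reduce with LiAlH4 to the 6,8‑diene‑11,12‑diol, protect as the acetonide, photooxygenate and reduce, desilylate and acetylate, remove the acetonide and Swern‑oxidise to the dial. This is longer but avoids the ynal.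

2. **Step 9 (photooxygenation).** The diene carries a formyl group and may react slowly or give ene or Kornblum–DeLaMare by‑products. Fallback: make the diene electron‑rich first by reducing the C11 aldehyde of 10 (NaBH4) and silylating it, then photooxygenate, acetylate, desilylate and re‑oxidise C11 (Dess–Martin) before the acetal hydrolysis.

3. **Step 8 (isomerisation).** It may give diene mixtures or the cis ring fusion. Fallback: drop the isomerisation and endoperoxide logic. On a diester adduct, hydroborate Δ5 (BH3, α face) to set 5α‑H and 6α‑OH directly, then introduce the 9α‑OH and Δ7 by deconjugative α‑hydroxylation of the 8‑ene diester dienolate (LDA, then Davis oxaziridine).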